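**Plan**

- Retrosynthesis: the C4–C6 interflavan bond is cut last (C4 cation of one flavan, C6 of ring A of the other), so both halves come from one flavan-4-ol monomer. In that monomer, ring C is cut at O1–C8a and at C2–C3.
- Enabling feature: C4 of ring C sits on C4a, ortho to C8a of ring A. Held as a ketone it makes C3 an enolate carbon and makes a fluorine on C8a an SNAr leaving group, so ring B with C2 and O1 can be annulated as an aroyl chloride onto a 2-fluoroaryl benzyloxymethyl ketone in one flask.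
- Forward order: ring A ketone, then ring C by acylation/SNAr (a flavonol ether), then cis-hydrogenation to the flavan-4-ol. This alcohol diverges to a 4β-thioether (electrophile) and a 4β-acetate (nucleophile), which are joined 4→6 by silver activation; deacetylation and debenzylation finish the route.
- Stereochemistry: C2 and C3 of both units come from catalyst-controlled syn addition of H2 to the planar C2=C3 bond. Every C4 comes from entry of the incoming group anti to the axial 3-benzyloxy group (cation capture or inversion).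

Key step: step 5

Remark: 3-fluorocatechol, 2-(benzyloxy)-N-methoxy-N-methylacetamide and 3,4-bis(benzyloxy)benzoic acid are taken as purchasable; flavan numbering is used, α is the face of the 2-aryl group and β the opposite face.
Remark: (R,R)-SINpEt·HBF4 is 1,3-bis[(R)-1-(naphthalen-1-yl)ethyl]-4,5-dihydroimidazolium tetrafluoroborate; it is assumed to be the antipode that adds H2 to the β face of the flavonol ether, otherwise the (S,S) salt is used.

**Step 1**
Reactants: 1 3-fluorobenzene-1,2-diol (3-fluorocatechol)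
Product: 2 1,2-bis(benzyloxy)-3-fluorobenzene
Conditions: BnBr (2.3 equiv), K2CO3 (2.5 equiv), DMF, 60 °C
Reagents that add atoms: benzyl bromide, BrCc1ccccc1
Why: Williamson etherification of both phenols installs the benzyl ethers that are carried to the last step; no stereocentre is involved.

**Step 2**
Reactants: 2 1,2-bis(benzyloxy)-3-fluorobenzene
Product: 3 1,2-bis(benzyloxy)-4-bromo-3-fluorobenzene
Conditions: NBS (1.05 equiv), MeCN, 0 °C to rt, dark
Reagents that add atoms: N-bromosuccinimide, O=C1CCC(=O)N1Br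
Why: Electrophilic aromatic bromination should go para to the C1 benzyloxy group, which conjugates freely, whereas the C2 ether flanked on both sides is twisted out of conjugation; this places bromine at C4 next to fluorine.

**Step 3**
Reactants: 3 1,2-bis(benzyloxy)-4-bromo-3-fluorobenzene; 4 2-(benzyloxy)-N-methoxy-N-methylacetamide
Product: 7 2-(benzyloxy)-1-[3,4-bis(benzyloxy)-2-fluorophenyl]ethan-1-one, via aryllithium 5 (not isolated), via lithium hemiaminal adduct 6 (not isolated)
Conditions: n-BuLi (1.05 equiv), THF, −78 °C; then 4, −78 to −40 °C; 1 M HCl quench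
Reagents that add atoms: none
Why: Bromine–lithium exchange at −78 °C is faster than loss of LiF to a benzyne, and the Weinreb ketone synthesis stops at the chelated adduct, so the ketone forms without over-addition.

**Step 4**
Reactants: 8 3,4-bis(benzyloxy)benzoic acid
Product: 9 3,4-bis(benzyloxy)benzoyl chloride
Conditions: (COCl)2 (1.3 equiv), DMF (cat.), CH2Cl2, 0 °C to rt; evaporate
Reagents that add atoms: oxalyl chloride, ClC(=O)C(=O)Cl
Why: Acid chloride formation through the chloroiminium species gives only volatile by-products, so 9 can be used crude.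

**Step 5**
Reactants: 7 2-(benzyloxy)-1-[3,4-bis(benzyloxy)-2-fluorophenyl]ethan-1-one; 9 3,4-bis(benzyloxy)benzoyl chloride
Product: 12 3,7,8-tris(benzyloxy)-2-[3,4-bis(benzyloxy)phenyl]-4H-chromen-4-one, via lithium enolate 10 (not isolated), via lithium diketonate 11 (not isolated)
Conditions: LiN(SiMe3)2 (2.4 equiv), THF/toluene, −78 °C; 9 (1.05 equiv), −78 to 0 °C; then DMF, 90 °C
Reagents that add atoms: none
Why: LiN(SiMe3)2 gives the chelated Z-lithium enolate 10, which is C-acylated at C3 by 9 (Claisen-type acylation, the C2–C3 bond); the second equivalent of base turns the 1,3-diketone into enolate 11, whose oxygen on C2 adds to C8a of ring A and expels fluoride through a Meisenheimer intermediate stabilised by the ortho C4 carbonyl (SNAr, the O1–C8a bond). The closest known reaction type is the Baker–Venkataraman acylation followed by SNAr closure of ortho-halogenated aryl 1,3-diketones to flavones. Ring C closes in the 6-endo-trig mode of an addition–elimination on the vinylogous acyl fluoride C8a=C4a–C4=O. No stereocentre is formed; the step delivers a planar C2=C3 bond on purpose, so that step 6 can set C2 and C3 together. The step needs C- over O-acylation, which the lithium counter-ion in toluene and the excess base (returning any enol ester to the diketonate) should secure. It also needs closure through the C2 oxygen only, which is secured by the benzyl cap on O3 (no five-membered benzofuranone) and by fluorine being the only leaving group ortho to a carbonyl.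

**Step 6**
Reactants: 12 3,7,8-tris(benzyloxy)-2-[3,4-bis(benzyloxy)phenyl]-4H-chromen-4-one
Product: 14 (2R,3R,4R)-3,7,8-tris(benzyloxy)-2-[3,4-bis(benzyloxy)phenyl]-3,4-dihydro-2H-chromen-4-ol (all-cis), via cis-ketone 13 (not isolated)
Conditions: Ru(cod)(2-methylallyl)2 (5 mol %), (R,R)-SINpEt·HBF4 (10 mol %), KOt-Bu (10 mol %), H2 (100 bar), toluene, 40 °C; then NaBH4, THF/MeOH, 0 °C
Reagents that add atoms: none
Why: Proposed new method: a chiral Ru–carbene hydride should add H2 syn across the C2=C3 bond of the pyranone from the β face (C2 Si, C3 Re) selected by the ligand pocket, so C2 and C3 arise cis in one event, and ketone 13, whose 3-benzyloxy group is axial, is then reduced by Ru–H or NaBH4 anti to that group to the all-cis alcohol; the closest known reaction type is the Ru–NHC-catalysed asymmetric hydrogenation of flavones and chromones to flavanones and cis-flavan-4-ols, not yet shown for 3-alkoxyflavones with a tetrasubstituted C2=C3 bond.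

**Step 7**
Reactants: 14 (2R,3R,4R)-3,7,8-tris(benzyloxy)-2-[3,4-bis(benzyloxy)phenyl]-3,4-dihydro-2H-chromen-4-ol
Product: 15 (2R,3S,4S)-4-(benzylsulfanyl)-3,7,8-tris(benzyloxy)-2-[3,4-bis(benzyloxy)phenyl]-3,4-dihydro-2H-chromene (2,3-cis-3,4-trans, 4β-thioether)
Conditions: BnSH (3 equiv), BF3·OEt2 (0.2 equiv), CH2Cl2, −30 to 0 °C
Reagents that add atoms: phenylmethanethiol, SCc1ccccc1
Why: BF3·OEt2 ionises the benzylic 4-hydroxyl (para to the 7-benzyloxy group) and the thiol should add to the C4 cation anti to the axial 3-benzyloxy group (acid-catalysed thiolysis of a flavan-4-ol), which sets the 4β thioether whatever the C4 configuration of 14.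

**Step 8**
Reactants: 14 (2R,3R,4R)-3,7,8-tris(benzyloxy)-2-[3,4-bis(benzyloxy)phenyl]-3,4-dihydro-2H-chromen-4-ol
Product: 16 (2R,3S,4S)-3,7,8-tris(benzyloxy)-2-[3,4-bis(benzyloxy)phenyl]-3,4-dihydro-2H-chromen-4-yl acetate (2,3-cis-3,4-trans, 4β-acetate)
Conditions: AcOH (2 equiv), PPh3 (1.5 equiv), DIAD (1.5 equiv), toluene, 0 °C to rt
Reagents that add atoms: acetic acid, CC(=O)O
Why: Mitsunobu esterification should invert the equatorial 4α-alcohol to the 4β-acetate, and an ion-pair pathway would give the same result because acetate then also enters anti to the axial 3-benzyloxy group; the acetate keeps this C4 oxygen from ionising in step 9.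

**Step 9**
Reactants: 15 (2R,3S,4S)-4-(benzylsulfanyl)-3,7,8-tris(benzyloxy)-2-[3,4-bis(benzyloxy)phenyl]-3,4-dihydro-2H-chromene; 16 (2R,3S,4S)-3,7,8-tris(benzyloxy)-2-[3,4-bis(benzyloxy)phenyl]-3,4-dihydro-2H-chromen-4-yl acetate
Product: 17 deca-O-benzyl (4β→6) dimer 4-acetate: the flavan unit of 15 bonded through C4 (bond β, trans to its 3-benzyloxy group) to C6 of ring A of 16; spatial arrangement at all six stereocentres as in 19
Conditions: AgBF4 (2.5 equiv), 2,6-di-tert-butyl-4-methylpyridine (1.2 equiv), 16 (3 equiv), THF/CH2Cl2, 0 °C, dark; 15 added over 2 h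
Reagents that add atoms: none
Why: AgBF4 abstracts the benzylthio group of 15 (thiophilic activation of a 4-thioflavan) and the C4 cation is trapped in a Friedel–Crafts alkylation by C6 of ring A of 16 (para to O1, ortho to the 7-benzyloxy group) anti to the axial 3-benzyloxy group, which sets the 4β interflavan bond; excess 16 and slow addition of 15 hold back self-condensation, and the acetate of 16 is inert to silver.

**Step 10**
Reactants: 17 deca-O-benzyl (4β→6) dimer 4-acetate
Product: 18 deca-O-benzyl (4β→6) dimer with free 4β-hydroxyl on the lower unit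
Conditions: K2CO3 (0.3 equiv), MeOH/THF, rt
Reagents that add atoms: none
Why: Base-catalysed transesterification removes the acetate by acyl–oxygen cleavage, so C4 of the lower unit keeps its configuration.

**Step 11**
Reactants: 18 deca-O-benzyl (4β→6) dimer with free 4β-hydroxyl on the lower unit
Product: 19 (2R,3R,4S)-2-(3,4-dihydroxyphenyl)-6-[(2R,3R,4S)-2-(3,4-dihydroxyphenyl)-3,7,8-trihydroxy-3,4-dihydro-2H-chromen-4-yl]-3,4-dihydro-2H-chromene-3,4,7,8-tetrol
Conditions: H2 (1 atm), Pd(OH)2/C, THF/MeOH, rt; filtered under argon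
Reagents that add atoms: none
Why: Hydrogenolysis of the ten benzyl ethers under neutral conditions at 1 atm should be faster than loss of the secondary benzylic 4-hydroxyl and touches none of the six stereocentres.

**Compound list**

1 | 3-fluorobenzene-1,2-diol | Oc1cccc(F)c1O | starting material
2 | 1,2-bis(benzyloxy)-3-fluorobenzene | Fc1cccc(OCc2ccccc2)c1OCc1ccccc1 | intermediate
3 | 1,2-bis(benzyloxy)-4-bromo-3-fluorobenzene | Fc1c(Br)ccc(OCc2ccccc2)c1OCc1ccccc1 | intermediate
4 | 2-(benzyloxy)-N-methoxy-N-methylacetamide | CON(C)C(=O)COCc1ccccc1 | starting material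
5 | [3,4-bis(benzyloxy)-2-fluorophenyl]lithium | [Li]c1ccc(OCc2ccccc2)c(OCc2ccccc2)c1F | intermediate
6 | lithium 2-(benzyloxy)-1-[3,4-bis(benzyloxy)-2-fluorophenyl]-1-[methoxy(methyl)amino]ethan-1-olate | [Li]OC(COCc1ccccc1)(N(C)OC)c1ccc(OCc2ccccc2)c(OCc2ccccc2)c1F | intermediate
7 | 2-(benzyloxy)-1-[3,4-bis(benzyloxy)-2-fluorophenyl]ethan-1-one | O=C(COCc1ccccc1)c1ccc(OCc2ccccc2)c(OCc2ccccc2)c1F | intermediate
8 | 3,4-bis(benzyloxy)benzoic acid | OC(=O)c1ccc(OCc2ccccc2)c(OCc2ccccc2)c1 | starting material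
9 | 3,4-bis(benzyloxy)benzoyl chloride | ClC(=O)c1ccc(OCc2ccccc2)c(OCc2ccccc2)c1 | intermediate
10 | lithium (Z)-2-(benzyloxy)-1-[3,4-bis(benzyloxy)-2-fluorophenyl]ethen-1-olate | [Li]O/C(=C\OCc1ccccc1)c1ccc(OCc2ccccc2)c(OCc2ccccc2)c1F | intermediate
11 | lithium enolate of 2-(benzyloxy)-1-[3,4-bis(benzyloxy)-2-fluorophenyl]-3-[3,4-bis(benzyloxy)phenyl]propane-1,3-dione | [Li]OC(=C(OCc1ccccc1)C(=O)c1ccc(OCc2ccccc2)c(OCc2ccccc2)c1F)c1ccc(OCc2ccccc2)c(OCc2ccccc2)c1 | intermediate
12 | 3,7,8-tris(benzyloxy)-2-[3,4-bis(benzyloxy)phenyl]-4H-chromen-4-one | O=c1c(OCc2ccccc2)c(-c2ccc(OCc3ccccc3)c(OCc3ccccc3)c2)oc2c(OCc3ccccc3)c(OCc3ccccc3)ccc12 | intermediate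
13 | (2R,3S)-3,7,8-tris(benzyloxy)-2-[3,4-bis(benzyloxy)phenyl]-2,3-dihydro-4H-chromen-4-one (2,3-cis) | O=C1[C@@H](OCc2ccccc2)[C@@H](c2ccc(OCc3ccccc3)c(OCc3ccccc3)c2)Oc2c1ccc(OCc1ccccc1)c2OCc1ccccc1 | intermediate
14 | (2R,3R,4R)-3,7,8-tris(benzyloxy)-2-[3,4-bis(benzyloxy)phenyl]-3,4-dihydro-2H-chromen-4-ol (all-cis) | O[C@H]1[C@@H](OCc2ccccc2)[C@@H](c2ccc(OCc3ccccc3)c(OCc3ccccc3)c2)Oc2c1ccc(OCc1ccccc1)c2OCc1ccccc1 | intermediate
15 | (2R,3S,4S)-4-(benzylsulfanyl)-3,7,8-tris(benzyloxy)-2-[3,4-bis(benzyloxy)phenyl]-3,4-dihydro-2H-chromene (2,3-cis-3,4-trans; the letter at C3 changes by the CIP rules only) | c1ccccc1CS[C@@H]1[C@@H](OCc2ccccc2)[C@@H](c2ccc(OCc3ccccc3)c(OCc3ccccc3)c2)Oc2c1ccc(OCc1ccccc1)c2OCc1ccccc1 | intermediate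
16 | (2R,3S,4S)-3,7,8-tris(benzyloxy)-2-[3,4-bis(benzyloxy)phenyl]-3,4-dihydro-2H-chromen-4-yl acetate (2,3-cis-3,4-trans) | CC(=O)O[C@@H]1[C@@H](OCc2ccccc2)[C@@H](c2ccc(OCc3ccccc3)c(OCc3ccccc3)c2)Oc2c1ccc(OCc1ccccc1)c2OCc1ccccc1 | intermediate
17 | deca-O-benzyl (4β→6) dimer 4-acetate: unit of 15 (2α-aryl, 3α-benzyloxy) joined by C4 (bond β) to C6 of 16; both units 2,3-cis-3,4-trans | c5ccccc5COc1ccc([C@H]2Oc3c(ccc(OCc5ccccc5)c3OCc5ccccc5)[C@H](c3cc4c(c(OCc5ccccc5)c3OCc5ccccc5)O[C@H](c3ccc(OCc5ccccc5)c(OCc5ccccc5)c3)[C@H](OCc5ccccc5)[C@H]4OC(C)=O)[C@H]2OCc5ccccc5)cc1OCc1ccccc1 | intermediate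
18 | deca-O-benzyl (4β→6) dimer with free 4β-hydroxyl on the lower unit; both units 2,3-cis-3,4-trans | c5ccccc5COc1ccc([C@H]2Oc3c(ccc(OCc5ccccc5)c3OCc5ccccc5)[C@H](c3cc4c(c(OCc5ccccc5)c3OCc5ccccc5)O[C@H](c3ccc(OCc5ccccc5)c(OCc5ccccc5)c3)[C@H](OCc5ccccc5)[C@H]4O)[C@H]2OCc5ccccc5)cc1OCc1ccccc1 | intermediate
19 | (2R,3R,4S)-2-(3,4-dihydroxyphenyl)-6-[(2R,3R,4S)-2-(3,4-dihydroxyphenyl)-3,7,8-trihydroxy-3,4-dihydro-2H-chromen-4-yl]-3,4-dihydro-2H-chromene-3,4,7,8-tetrol | Oc1ccc([C@H]2Oc3c(ccc(O)c3O)[C@H](c3cc4c(c(O)c3O)O[C@H](c3ccc(O)c(O)c3)[C@H](O)[C@H]4O)[C@H]2O)cc1O | target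

**Totals and risks**

Total step count: 11. Longest linear sequence: 9 steps (steps 1, 2, 3, 5, 6, 7, 9, 10, 11).

Steps most likely to fail:

Step 6 (labelled step). What may go wrong: slow turnover on the tetrasubstituted, alkoxy-bearing C2=C3 bond, weak facial selectivity, epimerisation of the intermediate ketone at C3 before the carbonyl is reduced, or partial reduction of arene rings. The fallback sets out from 12 and comes back at 14. 12 is hydrogenated over PtO2 in EtOAc (platinum spares aryl benzyl ethers); syn addition and carbonyl reduction anti to the axial 3-benzyloxy group should give the racemic all-cis alcohol, that is 14 together with its mirror image (2S,3S,4S)-3,7,8-tris(benzyloxy)-2-[3,4-bis(benzyloxy)phenyl]-3,4-dihydro-2H-chromen-4-ol F1. A lipase (Pseudomonas cepacia lipase or Candida antarctica lipase B, vinyl acetate, toluene, 40 °C) then serves for kinetic resolution. By the empirical rule for lipase acylation of aryl carbinols the 4S alcohol should react, giving (2S,3R,4S)-3,7,8-tris(benzyloxy)-2-[3,4-bis(benzyloxy)phenyl]-3,4-dihydro-2H-chromen-4-yl acetate F2, and unchanged 14 is separated by chromatography.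

Step 9. What may go wrong: the C4 cation is captured by ring A of a second molecule of the electrophile (self-condensation and oligomers), it loses a proton to a flav-3-ene, or it attacks the wrong ring position. The fallback sets out from 14 and comes back at 19; it blocks the competing position. NBS (CH2Cl2, −20 °C) should brominate 14 at C6 of ring A, its most electron-rich position, to give (2R,3R,4R)-6-bromo-3,7,8-tris(benzyloxy)-2-[3,4-bis(benzyloxy)phenyl]-3,4-dihydro-2H-chromen-4-ol F3. Thiolysis as in step 7 gives (2R,3S,4S)-4-(benzylsulfanyl)-6-bromo-3,7,8-tris(benzyloxy)-2-[3,4-bis(benzyloxy)phenyl]-3,4-dihydro-2H-chromene F4. Union with 16 under AgBF4 gives the 6-bromo derivative (upper unit) of dimer acetate 17 F5, whose electrophilic partner can no longer react through its own C6. K2CO3 in MeOH gives the 6-bromo derivative (upper unit) of dimer alcohol 18 F6. Hydrogenolysis over Pd(OH)2/C with NEt3 removes bromine and the benzyl groups together and gives 19.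

Step 11. What may go wrong: hydrogenolytic loss of the benzylic 4-hydroxyl of the lower unit, or its ionisation on a slightly acidic catalyst. The fallback sets out from 18 and comes back at 19; it carries this carbon through the hydrogenolysis as a ketone. Dess–Martin periodinane (CH2Cl2, NaHCO3, 0 °C) oxidises the only free hydroxyl of 18 to give the deca-O-benzyl dimer with a C4 ketone in the lower unit F7. Hydrogenolysis (H2, Pd(OH)2/C, THF/MeOH) gives the free phenolic dimer with a C4 ketone in the lower unit F8. Me4NBH(OAc)3 in MeCN/AcOH at −20 °C, bound to the free 3-hydroxyl, should deliver hydride to the same face of C4 and give the 3,4-trans diol 19.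

**Further compounds**

F1 | step 6 | (2S,3S,4S)-3,7,8-tris(benzyloxy)-2-[3,4-bis(benzyloxy)phenyl]-3,4-dihydro-2H-chromen-4-ol (enantiomer of 14) | O[C@@H]1[C@H](OCc2ccccc2)[C@H](c2ccc(OCc3ccccc3)c(OCc3ccccc3)c2)Oc2c1ccc(OCc1ccccc1)c2OCc1ccccc1
F2 | step 6 | (2S,3R,4S)-3,7,8-tris(benzyloxy)-2-[3,4-bis(benzyloxy)phenyl]-3,4-dihydro-2H-chromen-4-yl acetate (all-cis acetate of F1) | CC(=O)O[C@@H]1[C@H](OCc2ccccc2)[C@H](c2ccc(OCc3ccccc3)c(OCc3ccccc3)c2)Oc2c1ccc(OCc1ccccc1)c2OCc1ccccc1
F3 | step 9 | (2R,3R,4R)-6-bromo-3,7,8-tris(benzyloxy)-2-[3,4-bis(benzyloxy)phenyl]-3,4-dihydro-2H-chromen-4-ol | O[C@H]1[C@@H](OCc2ccccc2)[C@@H](c2ccc(OCc3ccccc3)c(OCc3ccccc3)c2)Oc2c1cc(Br)c(OCc1ccccc1)c2OCc1ccccc1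
F4 | step 9 | (2R,3S,4S)-4-(benzylsulfanyl)-6-bromo-3,7,8-tris(benzyloxy)-2-[3,4-bis(benzyloxy)phenyl]-3,4-dihydro-2H-chromene | c1ccccc1CS[C@@H]1[C@@H](OCc2ccccc2)[C@@H](c2ccc(OCc3ccccc3)c(OCc3ccccc3)c2)Oc2c1cc(Br)c(OCc1ccccc1)c2OCc1ccccc1
F5 | step 9 | 6-bromo derivative (upper unit) of dimer acetate 17 | c5ccccc5COc1ccc([C@H]2Oc3c(cc(Br)c(OCc5ccccc5)c3OCc5ccccc5)[C@H](c3cc4c(c(OCc5ccccc5)c3OCc5ccccc5)O[C@H](c3ccc(OCc5ccccc5)c(OCc5ccccc5)c3)[C@H](OCc5ccccc5)[C@H]4OC(C)=O)[C@H]2OCc5ccccc5)cc1OCc1ccccc1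
F6 | step 9 | 6-bromo derivative (upper unit) of dimer alcohol 18 | c5ccccc5COc1ccc([C@H]2Oc3c(cc(Br)c(OCc5ccccc5)c3OCc5ccccc5)[C@H](c3cc4c(c(OCc5ccccc5)c3OCc5ccccc5)O[C@H](c3ccc(OCc5ccccc5)c(OCc5ccccc5)c3)[C@H](OCc5ccccc5)[C@H]4O)[C@H]2OCc5ccccc5)cc1OCc1ccccc1
F7 | step 11 | deca-O-benzyl (4β→6) dimer with a C4 ketone in the lower unit | c5ccccc5COc1ccc([C@H]2Oc3c(ccc(OCc5ccccc5)c3OCc5ccccc5)[C@H](c3cc4c(c(OCc5ccccc5)c3OCc5ccccc5)O[C@H](c3ccc(OCc5ccccc5)c(OCc5ccccc5)c3)[C@H](OCc5ccccc5)C4=O)[C@H]2OCc5ccccc5)cc1OCc1ccccc1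
F8 | step 11 | free phenolic (4β→6) dimer with a C4 ketone in the lower unit | Oc1ccc([C@H]2Oc3c(ccc(O)c3O)[C@H](c3cc4c(c(O)c3O)O[C@H](c3ccc(O)c(O)c3)[C@H](O)C4=O)[C@H]2O)cc1O
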